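**Plan**

Ring A of the target (the dimethoxy ring: C1 arylethyl, C2 4-hydroxybenzyl, C3 and C5 OMe, C4 and C6 H) has oxygen on the alternate carbons C3 and C5 and carbon arms on the adjacent carbons C1 and C2. This is the imprint of a folded nonane-3,5,7-trione, so ring A can be closed by an aldol condensation.
Retrosynthesis: the two O–CH3 bonds go first, the phenols become benzyl ethers and the CH2–CH2 bridge becomes an E-styryl unit. The ring A C1–C2 bond is then cut (aldol), followed by the ring A C1–C6 bond (acylation of a diketone dianion), the bond from ring A C2 to its benzylic CH2 (alkylation of the acetylacetone dianion) and the styryl C=C (Horner–Wadsworth–Emmons).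
Forward: the chain is joined by alkylation (step 1), olefination (step 2) and acylation (step 3). Ring A, the only ring that is made, closes in step 4; O-methylation and one hydrogenation finish the synthesis.
Stereochemistry: the target has no stereocentre. The E-alkene from step 2 only blocks enolization on one side of the chain during ring closure and is removed by the last hydrogenation.

Key step: step 4

Remark: metal enolates, the phosphonate carbanion and the chelated tetrahedral adduct of step 3 are treated as metalated forms of numbered compounds and carry no numbers; compounds 1, 2, 4 and 5 are taken to be purchasable.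

Chain numbering used below for triketone 7: C1 is the styryl CH next to ring B (the 3-oxygenated phenyl ring), C3, C5 and C7 are the ketones, C9 is the CH2 on ring C (the 4-oxygenated phenyl ring).

**Step 1**
Reactants: 1 acetylacetone (pentane-2,4-dione); 2 4-(benzyloxy)benzyl chloride
Product: 3 6-[4-(benzyloxy)phenyl]hexane-2,4-dione
Conditions: 1 (1.5 equiv), LiN(i-Pr)2 (3.0 equiv), THF, −78 → 0 °C; then 2 (1.0 equiv), 0 °C → rt; 1 M HCl
Reagents that add atoms: none
Why: γ-alkylation of a β-diketone dianion, in which the terminal carbanion is far more nucleophilic than the delocalized central one and should displace the benzylic chloride by SN2 at the methyl carbon only, while the excess of dianion holds back a second alkylation.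

**Step 2**
Reactants: 4 3-(benzyloxy)benzaldehyde; 5 diethyl {2-[methoxy(methyl)amino]-2-oxoethyl}phosphonate
Product: 6 (E)-3-[3-(benzyloxy)phenyl]-N-methoxy-N-methylprop-2-enamide
Conditions: NaH, THF, 0 °C → rt
Reagents that add atoms: none
Why: Horner–Wadsworth–Emmons olefination with an amide-stabilized phosphonate anion, which should give the E-alkene under the usual thermodynamic control and delivers the Weinreb amide directly.

**Step 3**
Reactants: 3 6-[4-(benzyloxy)phenyl]hexane-2,4-dione; 6 (E)-3-[3-(benzyloxy)phenyl]-N-methoxy-N-methylprop-2-enamide
Product: 7 (E)-1-[3-(benzyloxy)phenyl]-9-[4-(benzyloxy)phenyl]non-1-ene-3,5,7-trione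
Conditions: 3 (1.2 equiv), LiN(i-Pr)2 (2.5 equiv), THF, −78 → 0 °C; then 6 (1.0 equiv), −78 → 0 °C; cold 1 M HCl to pH 4
Reagents that add atoms: none
Why: acylation of a β-diketone dianion with a Weinreb amide, in which the second deprotonation should occur kinetically at the methyl group and not at the C5 methylene, the hard terminal carbanion adds 1,2 to the unsaturated amide, and the chelated tetrahedral adduct neither over-reacts nor protonates unreacted dianion before the acidic quench.

**Step 4**
Reactants: 7 (E)-1-[3-(benzyloxy)phenyl]-9-[4-(benzyloxy)phenyl]non-1-ene-3,5,7-trione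
Product: 9 4-[4-(benzyloxy)benzyl]-5-[(E)-3-(benzyloxy)styryl]benzene-1,3-diol, via cyclic aldol adduct 8 (not isolated)
Conditions: KOH (1 M aq.), MeOH, degassed, Ar, 0 °C → rt; then 1 M HCl to pH 3
Reagents that add atoms: none
Why: Hydroxide deprotonates 7, and in a reversible pre-equilibrium the chain C8 methylene next to the C7 ketone is enolized and adds to the C3 styryl ketone, which forms the ring A C1–C2 bond and gives the cyclic aldol 8 (intramolecular aldol addition). The closure that makes ring A is a 6-(enolendo)-exo-trig attack, a mode that the Baldwin rules for enolates class as favoured. E1cB loss of water from 8 and enolization of the two remaining ring ketones then give the aromatic resorcinol irreversibly, which also drains reversible side equilibria such as oxa-Michael addition of an enol oxygen to the styryl ketone. The closest known reaction type is the base-induced cyclization of open-chain 1,3,5-triketones to 5-substituted resorcinols, the laboratory counterpart of polyketide folding. The site selectivity that is needed comes from the substrate: chain C8 is the only enolizable carbon whose attack on a ketone gives a six-membered ring, since the styryl double bond leaves no enolizable hydrogen at chain C2 and so rules out the mirror aldol that would exchange the two aryl arms, while base in place of acid keeps the closure on carbon (acid would close through oxygen to a 4-pyranone). No stereocentre remains in 9, because the two formed in 8 are lost on aromatization, so no stereocontrol is required.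

**Step 5**
Reactants: 9 4-[4-(benzyloxy)benzyl]-5-[(E)-3-(benzyloxy)styryl]benzene-1,3-diol
Product: 10 2-[4-(benzyloxy)benzyl]-1-[(E)-3-(benzyloxy)styryl]-3,5-dimethoxybenzene
Conditions: MeI, K2CO3, acetone, reflux, Ar
Reagents that add atoms: iodomethane, CI
Why: Williamson ether synthesis, in which both phenoxides should be O-methylated by SN2 under conditions (K2CO3 in acetone) that favour O- over C-alkylation and leave the benzyl ethers and the stilbene untouched.

**Step 6**
Reactants: 10 2-[4-(benzyloxy)benzyl]-1-[(E)-3-(benzyloxy)styryl]-3,5-dimethoxybenzene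
Product: 11 gymconopin D, 3-{2-[2-(4-hydroxybenzyl)-3,5-dimethoxyphenyl]ethyl}phenol
Conditions: H2 (1 atm), Pd/C (10 wt % Pd), EtOAc–MeOH, rt
Reagents that add atoms: none
Why: heterogeneous catalytic hydrogenation, which should saturate the stilbene double bond and cleave both benzyl ethers by hydrogenolysis in one operation, while the aryl methyl ethers and the diarylmethane CH2 are inert and no stereocentre arises.

**Compound list**

1 | acetylacetone (pentane-2,4-dione) | CC(=O)CC(C)=O | starting material
2 | 4-(benzyloxy)benzyl chloride, 1-(benzyloxy)-4-(chloromethyl)benzene | ClCc1ccc(OCc2ccccc2)cc1 | starting material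
3 | 6-[4-(benzyloxy)phenyl]hexane-2,4-dione | CC(=O)CC(=O)CCc1ccc(OCc2ccccc2)cc1 | intermediate
4 | 3-(benzyloxy)benzaldehyde | O=Cc1cccc(OCc2ccccc2)c1 | starting material
5 | diethyl {2-[methoxy(methyl)amino]-2-oxoethyl}phosphonate | CCOP(=O)(CC(=O)N(C)OC)OCC | starting material
6 | (E)-3-[3-(benzyloxy)phenyl]-N-methoxy-N-methylprop-2-enamide | CON(C)C(=O)/C=C/c1cccc(OCc2ccccc2)c1 | intermediate
7 | (E)-1-[3-(benzyloxy)phenyl]-9-[4-(benzyloxy)phenyl]non-1-ene-3,5,7-trione | O=C(/C=C/c1cccc(OCc2ccccc2)c1)CC(=O)CC(=O)CCc1ccc(OCc2ccccc2)cc1 | intermediate
8 | 4-[4-(benzyloxy)benzyl]-5-[(E)-3-(benzyloxy)styryl]-5-hydroxycyclohexane-1,3-dione (cyclic aldol, mixture of diastereomers, formed in the flask and not isolated) | O=C1CC(=O)C(Cc2ccc(OCc3ccccc3)cc2)C(O)(/C=C/c2cccc(OCc3ccccc3)c2)C1 | intermediate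
9 | 4-[4-(benzyloxy)benzyl]-5-[(E)-3-(benzyloxy)styryl]benzene-1,3-diol | Oc1cc(O)c(Cc2ccc(OCc3ccccc3)cc2)c(/C=C/c2cccc(OCc3ccccc3)c2)c1 | intermediate
10 | 2-[4-(benzyloxy)benzyl]-1-[(E)-3-(benzyloxy)styryl]-3,5-dimethoxybenzene | COc1cc(OC)c(Cc2ccc(OCc3ccccc3)cc2)c(/C=C/c2cccc(OCc3ccccc3)c2)c1 | intermediate
11 | gymconopin D, 3-{2-[2-(4-hydroxybenzyl)-3,5-dimethoxyphenyl]ethyl}phenol | COc1cc(CCc2cccc(O)c2)c(Cc2ccc(O)cc2)c(OC)c1 | target

**Step count**

Total: 6 steps. Longest linear sequence: 5 steps (1 → 3 → 7 → 9 → 10 → 11; the branch through 6 is equally long).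

**Steps most likely to fail**

Step 4. Hydroxide may cleave the triketone by retro-Claisen fragmentation, or the chain may close through oxygen (oxa-Michael addition to the styryl ketone, cyclodehydration to a 4-pyranone) faster than through carbon. The fallback gives up the ring closure and attaches the two arms to a ready-made 3,5-dimethoxybenzene unit; it sets out from aldehyde 4 and chloride 2 and returns at 10. Commercial diethyl (3,5-dimethoxybenzyl)phosphonate would be brominated with NBS in THF at 0 °C, para to one methoxy group and ortho to the other, to give diethyl (2-bromo-3,5-dimethoxybenzyl)phosphonate F1. Horner–Wadsworth–Emmons olefination of F1 with 4 (KOt-Bu, THF) should give 1-[(E)-3-(benzyloxy)styryl]-2-bromo-3,5-dimethoxybenzene F2. Zinc insertion into 2 (Zn dust, LiCl, THF, rt) would give [4-(benzyloxy)benzyl]zinc chloride F3, and Negishi coupling of F2 with F3 (Pd(OAc)2, SPhos, THF, 50 °C) should give 10, from which step 6 follows.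

Step 3. The second deprotonation of the diketone monoanion may take place at the C5 methylene in place of the methyl group, so that the acyl group enters on the wrong carbon, or the dianion may be quenched by proton transfer before it is acylated. The fallback reverses the order in which the two arms are attached, so that no choice of terminal site exists; it sets out from 1 and returns at 7. The dianion of acetylacetone 1 (LiN(i-Pr)2, 2 equiv, THF) would be acylated with Weinreb amide 6 to give (E)-8-[3-(benzyloxy)phenyl]oct-7-ene-2,4,6-trione F4. Its trianion (LiN(i-Pr)2, 3 equiv, THF, 0 °C) has only one terminal carbanion, at the methyl group, because the styryl end has no enolizable hydrogen. Alkylation with chloride 2 should therefore give 7.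

Step 1. Proton exchange between the dianion and the monoalkylated product may lead to a second alkylation at the other methyl group, and the electron-rich benzylic chloride may be consumed by the amide base. The fallback uses a masked diketone that can be alkylated only once; it sets out from 2 and returns at 3. Commercial 3,5-dimethylisoxazole would be lithiated at the 5-methyl group (n-BuLi, THF, −78 °C) and alkylated with 2 to give 5-{2-[4-(benzyloxy)phenyl]ethyl}-3-methylisoxazole F5. Reductive N–O cleavage (Mo(CO)6, H2O, MeCN, reflux), which spares the benzyl ether, should give (Z)-5-amino-1-[4-(benzyloxy)phenyl]hex-4-en-3-one F6. Hydrolysis of F6 (1 M HCl, THF, rt) should give diketone 3.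

**Further compounds**

F1 | step 4 | diethyl (2-bromo-3,5-dimethoxybenzyl)phosphonate | CCOP(=O)(Cc1cc(OC)cc(OC)c1Br)OCC
F2 | step 4 | 1-[(E)-3-(benzyloxy)styryl]-2-bromo-3,5-dimethoxybenzene | COc1cc(OC)c(Br)c(/C=C/c2cccc(OCc3ccccc3)c2)c1
F3 | step 4 | [4-(benzyloxy)benzyl]zinc chloride | Cl[Zn]Cc1ccc(OCc2ccccc2)cc1
F4 | step 3 | (E)-8-[3-(benzyloxy)phenyl]oct-7-ene-2,4,6-trione | CC(=O)CC(=O)CC(=O)/C=C/c1cccc(OCc2ccccc2)c1
F5 | step 1 | 5-{2-[4-(benzyloxy)phenyl]ethyl}-3-methylisoxazole | Cc1cc(CCc2ccc(OCc3ccccc3)cc2)on1
F6 | step 1 | (Z)-5-amino-1-[4-(benzyloxy)phenyl]hex-4-en-3-one | C/C(N)=C/C(=O)CCc1ccc(OCc2ccccc2)cc1
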